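**Plan**

- Numbering: ring A = C1–C5 and C10; ring B = C5–C10; C4 bears CH3 and CO2H; C8 and C9 bear CH3; the side chain C11–C15 sits on C9. In ring B the sp2 carbon C10 has its double bond outside that ring (to C1) and lies between the quaternary C9 and the C5 methine. With a C6=C7 bond added back, this is the retron of a [4+2] between a C5=C6–C7=C8 diene and the far π-bond (C9=C10) of a tethered C1=C10=C9 allene.
- Retrosynthesis: remove the acetates and protecting groups, re-install C6=C7, cut C5–C10 and C8–C9 together, then cut the allene at C9–CH3 and at C1–C10 (acetylide plus aldehyde), and finally cut C3–C4.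
- Forward: a C4/diene aldehyde (8 steps) and a side-chain alkyne from geraniol (5 steps) are joined at C1–C10. The chain is turned into the allene, and one rhodium-catalysed [4+2] closes rings A and B in the same step.
- Stereochemistry: C4 comes from an oxazolidinone-controlled trienolate allylation. C13 and C14 come from asymmetric epoxidation of geraniol and inverting hydrolysis. The C1 carbinol (transfer hydrogenation) is relayed to the allene axis and from there to C9. C5 and C8 follow from the (5E,7E)-diene and the methyl-endo approach.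

Key step: step 19

Assumption: the sodium trienolate of 8 is taken to react like a standard oxazolidinone enolate (α-methyl syn to the enolate oxygen, attack anti to the isopropyl group); if the facial sense were the opposite one, the enantiomeric auxiliary would be used with no other change.

**Route**

Step 1
Reactants: 1 (Z)-pent-2-en-1-ol; 2 methyl 2-(triphenylphosphoranylidene)propanoate
Product: 4 methyl (2E,4Z)-2-methylhepta-2,4-dienoate, via (Z)-pent-2-enal 3 (not isolated)
Conditions: DMP, NaHCO3, CH2Cl2, 0 °C; then 2, rt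
Reagents that add atoms: none
Why: One-pot Dess–Martin oxidation and Wittig olefination, in which the buffered Z-enal is trapped as formed by the α-branched stabilised ylide to give the (2E)-enoate with the (4Z)-bond kept; the 4Z geometry is wanted because it later forces the propenyl end of the diene to form E.

Step 2
Reactants: 4 methyl (2E,4Z)-2-methylhepta-2,4-dienoate
Product: 5 (2E,4Z)-2-methylhepta-2,4-dienoic acid
Conditions: LiOH, THF/MeOH/H2O, rt; then HCl (aq)
Reagents that add atoms: lithium hydroxide, [Li+].[OH-]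
Why: Saponification of an unhindered conjugated methyl ester, mild enough to leave both alkene geometries intact.

Step 3
Reactants: 5 (2E,4Z)-2-methylhepta-2,4-dienoic acid; 6 (R)-4-isopropyl-1,3-oxazolidin-2-one
Product: 8 (R)-4-isopropyl-3-[(2E,4Z)-2-methylhepta-2,4-dienoyl]-1,3-oxazolidin-2-one, via pivalic mixed anhydride 7 (not isolated)
Conditions: PivCl, Et3N, THF, −20 °C; then 6, LiCl, −20 °C → rt
Reagents that add atoms: none
Why: N-Acylation of the oxazolidinone through the mixed pivalic anhydride under LiCl/Et3N activation, a standard way to attach this auxiliary to an enoic acid.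

Step 4
Reactants: 8 (R)-4-isopropyl-3-[(2E,4Z)-2-methylhepta-2,4-dienoyl]-1,3-oxazolidin-2-one; 9 allyl iodide
Product: 11 (R)-4-isopropyl-3-[(2S,3E,5E)-2-methyl-2-(prop-2-en-1-yl)hepta-3,5-dienoyl]-1,3-oxazolidin-2-one, via sodium trienolate 10 (not isolated)
Conditions: NaN(SiMe3)2, THF, −78 °C; then 9, −78 → −40 °C
Reagents that add atoms: none
Why: Auxiliary-controlled deconjugative α-alkylation of an extended imide enolate: the base removes the C6 proton, allylic 1,3-strain in the 4Z substrate makes both new double bonds E, and allyl iodide should enter at the α-carbon anti to the isopropyl group to set the quaternary carbon (future C4) as S.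

Step 5
Reactants: 11 (R)-4-isopropyl-3-[(2S,3E,5E)-2-methyl-2-(prop-2-en-1-yl)hepta-3,5-dienoyl]-1,3-oxazolidin-2-one
Product: 13 (2S,3E,5E)-2-methyl-2-(prop-2-en-1-yl)hepta-3,5-dienoic acid, via peroxy acid 12 (not isolated)
Conditions: LiOH, H2O2, THF/H2O, 0 °C; then Na2SO3 (aq); then HCl (aq)
Reagents that add atoms: hydrogen peroxide, OO
Why: Hydroperoxide cleavage of the N-acyl oxazolidinone, in which the small α-effect nucleophile attacks the exocyclic carbonyl even of a hindered imide, sulfite reduces the peracid, and the quaternary centre cannot epimerise.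

Step 6
Reactants: 13 (2S,3E,5E)-2-methyl-2-(prop-2-en-1-yl)hepta-3,5-dienoic acid
Product: 14 2-(trimethylsilyl)ethyl (2S,3E,5E)-2-methyl-2-(prop-2-en-1-yl)hepta-3,5-dienoate
Conditions: Me3SiCH2CH2OH, EDC·HCl, DMAP (cat.), CH2Cl2, rt
Reagents that add atoms: 2-(trimethylsilyl)ethanol, C[Si](C)(C)CCO
Why: Steglich esterification at room temperature (no heating, so the 1,5-diene cannot undergo Cope rearrangement); this ester is chosen because fluoride will free the acid at the end together with the silyl ethers.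

Step 7
Reactants: 14 2-(trimethylsilyl)ethyl (2S,3E,5E)-2-methyl-2-(prop-2-en-1-yl)hepta-3,5-dienoate
Product: 16 2-(trimethylsilyl)ethyl (2S,3E,5E)-2-(3-hydroxypropyl)-2-methylhepta-3,5-dienoate, via B-alkyl-9-BBN adduct 15 (not isolated)
Conditions: 9-BBN, THF, 0 °C → rt; then H2O2, NaOH (aq), 0 °C
Reagents that add atoms: hydrogen peroxide, OO
Why: Anti-Markovnikov hydroboration–oxidation, in which 9-BBN should take the monosubstituted allyl alkene far faster than the internal, conjugated, 1,2-disubstituted diene.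

Step 8
Reactants: 16 2-(trimethylsilyl)ethyl (2S,3E,5E)-2-(3-hydroxypropyl)-2-methylhepta-3,5-dienoate
Product: 17 2-(trimethylsilyl)ethyl (2S,3E,5E)-2-methyl-2-(3-oxopropyl)hepta-3,5-dienoate
Conditions: DMP, NaHCO3, CH2Cl2, 0 °C → rt
Reagents that add atoms: none
Why: Dess–Martin oxidation of a primary alcohol to the aldehyde (future C1) under neutral conditions that leave diene and ester alone.

Step 9
Reactants: 18 geraniol
Product: 19 (2S,3S)-2,3-epoxygeraniol
Conditions: Ti(OiPr)4 (5 mol%), L-(+)-diethyl tartrate (6 mol%), t-BuOOH, 4 Å molecular sieves, CH2Cl2, −20 °C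
Reagents that add atoms: tert-butyl hydroperoxide, CC(C)(C)OO
Why: Sharpless asymmetric epoxidation: the allylic hydroxyl directs titanium to the 2,3-alkene only, and the L-(+)-tartrate ligand selects the face that gives the (2S,3S)-epoxide (future C14, and C13 after inversion).

Step 10
Reactants: 19 (2S,3S)-2,3-epoxygeraniol
Product: 20 (2S,3R)-3,7-dimethyloct-6-ene-1,2,3-triol
Conditions: HClO4 (cat.), THF/H2O, 0 °C → rt
Reagents that add atoms: water, O
Why: Acid-catalysed epoxide hydrolysis, in which water opens the protonated epoxide at the tertiary carbon with inversion, so the product should carry C13 as R and C14 as S.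

Step 11
Reactants: 20 (2S,3R)-3,7-dimethyloct-6-ene-1,2,3-triol
Product: 21 (2S,3R)-3,7-dimethyl-1,2,3-tris(triethylsilyloxy)oct-6-ene
Conditions: Et3SiOTf, 2,6-lutidine, CH2Cl2, −78 → 0 °C
Reagents that add atoms: triethylsilyl trifluoromethanesulfonate, CC[Si](CC)(CC)OS(=O)(=O)C(F)(F)F
Why: Silylation with the silyl triflate, which is reactive enough to cover the tertiary hydroxyl as well as the primary and secondary ones.

Step 12
Reactants: 21 (2S,3R)-3,7-dimethyl-1,2,3-tris(triethylsilyloxy)oct-6-ene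
Product: 23 (4R,5S)-4-methyl-4,5,6-tris(triethylsilyloxy)hexanal, via ozonide 22 (not isolated)
Conditions: O3, CH2Cl2, −78 °C; then PPh3, −78 °C → rt
Reagents that add atoms: ozone, [O-][O+]=O
Why: Ozonolysis with reductive work-up of the only alkene, which releases acetone and the aldehyde whose carbon becomes C9.

Step 13
Reactants: 23 (4R,5S)-4-methyl-4,5,6-tris(triethylsilyloxy)hexanal
Product: 24 (2S,3R)-3-methyl-1,2,3-tris(triethylsilyloxy)hept-6-yne
Conditions: dimethyl (1-diazo-2-oxopropyl)phosphonate, K2CO3, MeOH, 0 °C → rt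
Reagents that add atoms: dimethyl (1-diazo-2-oxopropyl)phosphonate, CC(=O)C(=[N+]=[N-])P(=O)(OC)OC
Why: Ohira–Bestmann (Seyferth–Gilbert) homologation of the aldehyde to the terminal alkyne (C9≡C10) under mild carbonate conditions that the silyl ethers should tolerate.

Step 14
Reactants: 24 (2S,3R)-3-methyl-1,2,3-tris(triethylsilyloxy)hept-6-yne; 17 2-(trimethylsilyl)ethyl (2S,3E,5E)-2-methyl-2-(3-oxopropyl)hepta-3,5-dienoate
Product: 26 2-(trimethylsilyl)ethyl (2S,3E,5E)-2-[(8R,9S)-3-hydroxy-8-methyl-8,9,10-tris(triethylsilyloxy)dec-4-yn-1-yl]-2-methylhepta-3,5-dienoate (C1 carbinol epimers), via lithium acetylide 25 (not isolated)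
Conditions: n-BuLi, THF, −78 °C; then 17, −78 °C; NH4Cl (aq)
Reagents that add atoms: none
Why: 1,2-Addition of a lithium acetylide to an aldehyde, joining the fragments at C1–C10 in 1:1 stoichiometry; the hindered quaternary ester is not attacked at −78 °C and the carbinol centre is left unset because steps 15 and 16 set it.

Step 15
Reactants: 26 2-(trimethylsilyl)ethyl (2S,3E,5E)-2-[(8R,9S)-3-hydroxy-8-methyl-8,9,10-tris(triethylsilyloxy)dec-4-yn-1-yl]-2-methylhepta-3,5-dienoate (C1 carbinol epimers)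
Product: 27 2-(trimethylsilyl)ethyl (2S,3E,5E)-2-methyl-2-[(8R,9S)-8-methyl-3-oxo-8,9,10-tris(triethylsilyloxy)dec-4-yn-1-yl]hepta-3,5-dienoate
Conditions: DMP, NaHCO3, CH2Cl2, 0 °C → rt
Reagents that add atoms: none
Why: Dess–Martin oxidation of the propargylic alcohol to the alkynyl ketone, which merges both carbinol epimers into one compound.

Step 16
Reactants: 27 2-(trimethylsilyl)ethyl (2S,3E,5E)-2-methyl-2-[(8R,9S)-8-methyl-3-oxo-8,9,10-tris(triethylsilyloxy)dec-4-yn-1-yl]hepta-3,5-dienoate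
Product: 28 2-(trimethylsilyl)ethyl (2S,3E,5E)-2-[(3R,8R,9S)-3-hydroxy-8-methyl-8,9,10-tris(triethylsilyloxy)dec-4-yn-1-yl]-2-methylhepta-3,5-dienoate
Conditions: Ru[(R,R)-TsDPEN](p-cymene) (16-electron amido complex, 2 mol%), i-PrOH, rt
Reagents that add atoms: none
Why: Noyori asymmetric transfer hydrogenation of an alkynyl ketone, which reduces only the carbonyl and, with the alkynyl group acting as the π-substituent, should give the (R)-carbinol at C1 under catalyst control.

Step 17
Reactants: 28 2-(trimethylsilyl)ethyl (2S,3E,5E)-2-[(3R,8R,9S)-3-hydroxy-8-methyl-8,9,10-tris(triethylsilyloxy)dec-4-yn-1-yl]-2-methylhepta-3,5-dienoate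
Product: 29 2-(trimethylsilyl)ethyl (2S,3E,5E)-2-[(3R,8R,9S)-3-(methanesulfonyloxy)-8-methyl-8,9,10-tris(triethylsilyloxy)dec-4-yn-1-yl]-2-methylhepta-3,5-dienoate
Conditions: MsCl, Et3N, CH2Cl2, −78 → −30 °C; used crude
Reagents that add atoms: methanesulfonyl chloride, CS(=O)(=O)Cl
Why: O-Sulfonylation of the secondary propargylic alcohol, which does not touch the C1–O bond and so keeps the R configuration.

Step 18
Reactants: 29 2-(trimethylsilyl)ethyl (2S,3E,5E)-2-[(3R,8R,9S)-3-(methanesulfonyloxy)-8-methyl-8,9,10-tris(triethylsilyloxy)dec-4-yn-1-yl]-2-methylhepta-3,5-dienoate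
Product: 30 2-(trimethylsilyl)ethyl (2S,3E,5E)-2-[(8R,9S)-5,8-dimethyl-8,9,10-tris(triethylsilyloxy)deca-3,4-dien-1-yl]-2-methylhepta-3,5-dienoate with the C1=C10=C9 allene axis R (aR)
Conditions: MeMgBr, CuBr·SMe2, LiBr, THF, −78 → −30 °C
Reagents that add atoms: methylmagnesium bromide, C[Mg]Br
Why: Anti-SN2′ substitution of a propargylic mesylate by a methylcopper reagent, in which methyl is delivered to C9 on the face opposite the leaving group so that the (R)-carbinol becomes the (R)-allene axis; the magnesium bromocuprate is preferred because it is less prone to racemise allenes.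

Step 19
Reactants: 30 2-(trimethylsilyl)ethyl (2S,3E,5E)-2-[(8R,9S)-5,8-dimethyl-8,9,10-tris(triethylsilyloxy)deca-3,4-dien-1-yl]-2-methylhepta-3,5-dienoate with the C1=C10=C9 allene axis R (aR)
Product: 31 2-(trimethylsilyl)ethyl (1S,5S,6R,8aS)-1,5,6-trimethyl-5-[(3R,4S)-3-methyl-3,4,5-tris(triethylsilyloxy)pentyl]-1,2,3,5,6,8a-hexahydronaphthalene-1-carboxylate (C1=C10 and C6=C7 in the numbering of the plan)
Conditions: [Rh(cod)Cl]2 (5 mol%), P(O-2-PhC6H4)3 (25 mol%), degassed THF, 45–60 °C
Reagents that add atoms: none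
Why: Proposed new method: monovalent rhodium carrying the π-acidic phosphite is expected to couple the s-cis diene with the allene π-bond remote from the tether (C5–C10 first, giving a rhodacycle with an allyl unit over C6–C8 and C9 on the metal) and then to close C8–C9 by reductive elimination, a stepwise [4+2]; the closest known reaction type is the rhodium- or nickel-phosphite-catalysed intramolecular diene–allene [4+2] cycloaddition, in which rhodium is the metal that takes the distal π-bond, but it has not been shown for an allene terminus that becomes a quaternary carbon beside a tertiary one. Ring A closes through the three-carbon tether by 6-exo attack of C5 on the central allene carbon C10, which leaves C1=C10 inside that ring, and ring B closes as the six-membered ring of the [4+2] through the two new σ-bonds. C9 is set by the allene axis alone, because the tether lets the diene reach the C9=C10 bond from one side only; C5 and C8 follow from suprafacial addition to the (5E,7E)-diene (C4 and the C8 methyl cis) in the orientation that puts the small C9 methyl, not the C11 chain, under the diene (C9 methyl cis to C8 methyl). The step needs distal over proximal π-bond selectivity, secured by the choice of rhodium and by a tether length that makes distal attack a six-ring closure, and it needs the axis to survive until C8–C9 forms.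

Step 20
Reactants: 31 2-(trimethylsilyl)ethyl (1S,5S,6R,8aS)-1,5,6-trimethyl-5-[(3R,4S)-3-methyl-3,4,5-tris(triethylsilyloxy)pentyl]-1,2,3,5,6,8a-hexahydronaphthalene-1-carboxylate
Product: 32 2-(trimethylsilyl)ethyl (1S,5S,6R,8aS)-1,5,6-trimethyl-5-[(3R,4S)-3-methyl-3,4,5-tris(triethylsilyloxy)pentyl]-1,2,3,5,6,7,8,8a-octahydronaphthalene-1-carboxylate
Conditions: 2-O2NC6H4SO2NHNH2, Et3N, CH2Cl2, rt
Reagents that add atoms: none
Why: Diimide reduction, a concerted syn transfer of H2 that should take the cis-disubstituted C6=C7 bond much faster than the trisubstituted, hindered C1=C10 bond and creates no stereocentre.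

Step 21
Reactants: 32 2-(trimethylsilyl)ethyl (1S,5S,6R,8aS)-1,5,6-trimethyl-5-[(3R,4S)-3-methyl-3,4,5-tris(triethylsilyloxy)pentyl]-1,2,3,5,6,7,8,8a-octahydronaphthalene-1-carboxylate
Product: 33 (1S,5S,6R,8aS)-5-[(3R,4S)-3,4,5-trihydroxy-3-methylpentyl]-1,5,6-trimethyl-1,2,3,5,6,7,8,8a-octahydronaphthalene-1-carboxylic acid
Conditions: Bu4NF, THF, rt → 45 °C; then 0.5 M HCl to pH 4
Reagents that add atoms: none
Why: Fluoride-mediated global deprotection: the three triethylsilyl ethers are cleaved and the 2-(trimethylsilyl)ethyl ester fragments by β-elimination to the carboxylate, ethene and Me3SiF.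

Step 22
Reactants: 33 (1S,5S,6R,8aS)-5-[(3R,4S)-3,4,5-trihydroxy-3-methylpentyl]-1,5,6-trimethyl-1,2,3,5,6,7,8,8a-octahydronaphthalene-1-carboxylic acid
Product: 34 (1S,5S,6R,8aS)-5-[(3R,4S)-4,5-diacetoxy-3-hydroxy-3-methylpentyl]-1,5,6-trimethyl-1,2,3,5,6,7,8,8a-octahydronaphthalene-1-carboxylic acid (CNP0224606.1)
Conditions: Ac2O, pyridine, 0 °C → rt; then H2O/THF
Reagents that add atoms: acetic anhydride, CC(=O)OC(C)=O
Why: Acetylation with Ac2O/pyridine of the primary and secondary hydroxyls only, since the tertiary C13 hydroxyl is too hindered without an acyl-transfer catalyst and any mixed anhydride at the acid is hydrolysed in the aqueous work-up.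

**Compound list**

1 | (Z)-pent-2-en-1-ol | CC/C=C\CO | starting material
2 | methyl 2-(triphenylphosphoranylidene)propanoate | COC(=O)C(C)=P(c1ccccc1)(c1ccccc1)c1ccccc1 | starting material
3 | (Z)-pent-2-enal (formed in situ) | CC/C=C\C=O | intermediate
4 | methyl (2E,4Z)-2-methylhepta-2,4-dienoate | CC/C=C\C=C(/C)C(=O)OC | intermediate
5 | (2E,4Z)-2-methylhepta-2,4-dienoic acid | CC/C=C\C=C(/C)C(=O)O | intermediate
6 | (R)-4-isopropyl-1,3-oxazolidin-2-one | CC(C)[C@@H]1COC(=O)N1 | starting material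
7 | (2E,4Z)-2-methylhepta-2,4-dienoic pivalic anhydride (formed in situ) | CC/C=C\C=C(/C)C(=O)OC(=O)C(C)(C)C | intermediate
8 | (R)-4-isopropyl-3-[(2E,4Z)-2-methylhepta-2,4-dienoyl]-1,3-oxazolidin-2-one | CC/C=C\C=C(/C)C(=O)N1[C@H](C(C)C)COC1=O | intermediate
9 | allyl iodide (3-iodoprop-1-ene) | C=CCI | starting material
10 | sodium trienolate of 8 (C6 deprotonated; 3E,5E; enolate oxygen syn to the 2-methyl group; formed in situ) | C/C=C/C=C/C(C)=C(/[O-])N1[C@H](C(C)C)COC1=O.[Na+] | intermediate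
11 | (R)-4-isopropyl-3-[(2S,3E,5E)-2-methyl-2-(prop-2-en-1-yl)hepta-3,5-dienoyl]-1,3-oxazolidin-2-one | C/C=C/C=C/[C@@](C)(C(=O)N1[C@H](C(C)C)COC1=O)CC=C | intermediate
12 | (2S,3E,5E)-2-methyl-2-(prop-2-en-1-yl)hepta-3,5-dieneperoxoic acid (formed in situ as its lithium salt) | C/C=C/C=C/[C@@](C)(C(=O)OO)CC=C | intermediate
13 | (2S,3E,5E)-2-methyl-2-(prop-2-en-1-yl)hepta-3,5-dienoic acid | C/C=C/C=C/[C@@](C)(C(=O)O)CC=C | intermediate
14 | 2-(trimethylsilyl)ethyl (2S,3E,5E)-2-methyl-2-(prop-2-en-1-yl)hepta-3,5-dienoate | C/C=C/C=C/[C@@](C)(C(=O)OCC[Si](C)(C)C)CC=C | intermediate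
15 | B-alkyl-9-BBN adduct of 14 (boron on the terminal carbon; formed in situ) | C/C=C/C=C/[C@@](C)(C(=O)OCC[Si](C)(C)C)CCCB1C2CCCC1CCC2 | intermediate
16 | 2-(trimethylsilyl)ethyl (2S,3E,5E)-2-(3-hydroxypropyl)-2-methylhepta-3,5-dienoate | C/C=C/C=C/[C@@](C)(C(=O)OCC[Si](C)(C)C)CCCO | intermediate
17 | 2-(trimethylsilyl)ethyl (2S,3E,5E)-2-methyl-2-(3-oxopropyl)hepta-3,5-dienoate | C/C=C/C=C/[C@@](C)(C(=O)OCC[Si](C)(C)C)CCC=O | intermediate
18 | geraniol, (2E)-3,7-dimethylocta-2,6-dien-1-ol | CC(C)=CCC/C(C)=C/CO | starting material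
19 | (2S,3S)-2,3-epoxygeraniol, [(2S,3S)-3-methyl-3-(4-methylpent-3-en-1-yl)oxiran-2-yl]methanol | CC(C)=CCC[C@]1(C)O[C@H]1CO | intermediate
20 | (2S,3R)-3,7-dimethyloct-6-ene-1,2,3-triol | CC(C)=CCC[C@@](C)(O)[C@@H](O)CO | intermediate
21 | (2S,3R)-3,7-dimethyl-1,2,3-tris(triethylsilyloxy)oct-6-ene | CC(C)=CCC[C@@](C)(O[Si](CC)(CC)CC)[C@@H](O[Si](CC)(CC)CC)CO[Si](CC)(CC)CC | intermediate
22 | ozonide (1,2,4-trioxolane) of 21 (formed in situ) | CC1(C)OOC(CC[C@@](C)(O[Si](CC)(CC)CC)[C@@H](O[Si](CC)(CC)CC)CO[Si](CC)(CC)CC)O1 | intermediate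
23 | (4R,5S)-4-methyl-4,5,6-tris(triethylsilyloxy)hexanal | O=CCC[C@@](C)(O[Si](CC)(CC)CC)[C@@H](O[Si](CC)(CC)CC)CO[Si](CC)(CC)CC | intermediate
24 | (2S,3R)-3-methyl-1,2,3-tris(triethylsilyloxy)hept-6-yne | C#CCC[C@@](C)(O[Si](CC)(CC)CC)[C@@H](O[Si](CC)(CC)CC)CO[Si](CC)(CC)CC | intermediate
25 | lithium acetylide of 24 (formed in situ) | [Li+].[C-]#CCC[C@@](C)(O[Si](CC)(CC)CC)[C@@H](O[Si](CC)(CC)CC)CO[Si](CC)(CC)CC | intermediate
26 | 2-(trimethylsilyl)ethyl (2S,3E,5E)-2-[(8R,9S)-3-hydroxy-8-methyl-8,9,10-tris(triethylsilyloxy)dec-4-yn-1-yl]-2-methylhepta-3,5-dienoate (C1 carbinol epimers) | C/C=C/C=C/[C@@](C)(C(=O)OCC[Si](C)(C)C)CCC(O)C#CCC[C@@](C)(O[Si](CC)(CC)CC)[C@@H](O[Si](CC)(CC)CC)CO[Si](CC)(CC)CC | intermediate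
27 | 2-(trimethylsilyl)ethyl (2S,3E,5E)-2-methyl-2-[(8R,9S)-8-methyl-3-oxo-8,9,10-tris(triethylsilyloxy)dec-4-yn-1-yl]hepta-3,5-dienoate | C/C=C/C=C/[C@@](C)(C(=O)OCC[Si](C)(C)C)CCC(=O)C#CCC[C@@](C)(O[Si](CC)(CC)CC)[C@@H](O[Si](CC)(CC)CC)CO[Si](CC)(CC)CC | intermediate
28 | 2-(trimethylsilyl)ethyl (2S,3E,5E)-2-[(3R,8R,9S)-3-hydroxy-8-methyl-8,9,10-tris(triethylsilyloxy)dec-4-yn-1-yl]-2-methylhepta-3,5-dienoate | C/C=C/C=C/[C@@](C)(C(=O)OCC[Si](C)(C)C)CC[C@@H](O)C#CCC[C@@](C)(O[Si](CC)(CC)CC)[C@@H](O[Si](CC)(CC)CC)CO[Si](CC)(CC)CC | intermediate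
29 | 2-(trimethylsilyl)ethyl (2S,3E,5E)-2-[(3R,8R,9S)-3-(methanesulfonyloxy)-8-methyl-8,9,10-tris(triethylsilyloxy)dec-4-yn-1-yl]-2-methylhepta-3,5-dienoate | C/C=C/C=C/[C@@](C)(C(=O)OCC[Si](C)(C)C)CC[C@@H](OS(C)(=O)=O)C#CCC[C@@](C)(O[Si](CC)(CC)CC)[C@@H](O[Si](CC)(CC)CC)CO[Si](CC)(CC)CC | intermediate
30 | 2-(trimethylsilyl)ethyl (2S,3E,5E)-2-[(8R,9S)-5,8-dimethyl-8,9,10-tris(triethylsilyloxy)deca-3,4-dien-1-yl]-2-methylhepta-3,5-dienoate, allene axis R (aR) | C/C=C/C=C/[C@@](C)(C(=O)OCC[Si](C)(C)C)CCC=[C@]=C(C)CC[C@@](C)(O[Si](CC)(CC)CC)[C@@H](O[Si](CC)(CC)CC)CO[Si](CC)(CC)CC | intermediate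
31 | 2-(trimethylsilyl)ethyl (1S,5S,6R,8aS)-1,5,6-trimethyl-5-[(3R,4S)-3-methyl-3,4,5-tris(triethylsilyloxy)pentyl]-1,2,3,5,6,8a-hexahydronaphthalene-1-carboxylate | CC[Si](CC)(CC)OC[C@H](O[Si](CC)(CC)CC)[C@](C)(O[Si](CC)(CC)CC)CC[C@]1(C)C2=CCC[C@](C)(C(=O)OCC[Si](C)(C)C)[C@H]2C=C[C@H]1C | intermediate
32 | 2-(trimethylsilyl)ethyl (1S,5S,6R,8aS)-1,5,6-trimethyl-5-[(3R,4S)-3-methyl-3,4,5-tris(triethylsilyloxy)pentyl]-1,2,3,5,6,7,8,8a-octahydronaphthalene-1-carboxylate | CC[Si](CC)(CC)OC[C@H](O[Si](CC)(CC)CC)[C@](C)(O[Si](CC)(CC)CC)CC[C@]1(C)C2=CCC[C@](C)(C(=O)OCC[Si](C)(C)C)[C@H]2CC[C@H]1C | intermediate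
33 | (1S,5S,6R,8aS)-5-[(3R,4S)-3,4,5-trihydroxy-3-methylpentyl]-1,5,6-trimethyl-1,2,3,5,6,7,8,8a-octahydronaphthalene-1-carboxylic acid | OC[C@H](O)[C@](C)(O)CC[C@]1(C)C2=CCC[C@](C)(C(=O)O)[C@H]2CC[C@H]1C | intermediate
34 | (1S,5S,6R,8aS)-5-[(3R,4S)-4,5-diacetoxy-3-hydroxy-3-methylpentyl]-1,5,6-trimethyl-1,2,3,5,6,7,8,8a-octahydronaphthalene-1-carboxylic acid (CNP0224606.1) | CC(=O)OC[C@H](OC(C)=O)[C@](C)(O)CC[C@]1(C)C2=CCC[C@](C)(C(=O)O)[C@H]2CC[C@H]1C | target

**Count**

Total steps: 22. Longest linear sequence: 17 steps (steps 1–8, then 14–22); steps 9–13 form the second branch.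

**Steps most likely to fail**

Step 19. The cycloaddition may stall at the fully substituted C9 terminus, may divert to the proximal π-bond (a hydrindane), may lose the axial information through the allyl-rhodium intermediate, or may not separate the two diene orientations well. The fallback uses known chemistry with a carbonyl-activated dienophile; it sets out from alkyne 24 and aldehyde 17 and returns at 31. Zirconium-catalysed methylalumination of 24 (Me3Al, Cp2ZrCl2; then I2) should give the (E)-alkenyl iodide F1. Iodine–lithium exchange (t-BuLi, −78 °C) and addition to 17 give the allylic alcohol F2 (C1 epimers), which DMP oxidises to the (E)-trienone F3. The enone activates C9=C10, and a thermal or Me2AlCl-promoted intramolecular Diels–Alder reaction in the carbonyl-endo arrangement (C9 methyl endo, side chain exo) forms the same C5–C10 and C8–C9 bonds and should give the cis-fused decalone F4. In this variant C4 alone selects the diene face, so F4 may have to be separated from its C5/C8/C9 diastereomer. Enol triflate formation towards the ring-fusion carbon under thermodynamic control (Tf2O, 2,6-di-tert-butyl-4-methylpyridine) gives the enol triflate F5, and palladium-catalysed formate reduction (Pd(OAc)2, PPh3, Bu3N, HCO2H, DMF) removes the triflate to give 31.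

Step 4. The trienolate may be alkylated with poor or reversed facial selectivity, or partly at the γ- or ε-carbon. The fallback builds the quaternary carbon racemically and uses the auxiliary as a resolving group; it sets out from acid 5 and returns at 11. The dilithium dienediolate of 5 (2 equiv LiN(iPr)2, THF/DMPU) is allylated at the α-carbon with allyl bromide to give the racemic acid F6, with the diene geometry arising as in step 4. Oxalyl chloride gives the acid chloride F7, which acylates lithiated 6 to give 11 together with its C2 epimer F8. The two imides are diastereomers and are separated by chromatography or crystallisation, and 11 continues at step 5.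

Step 1. The Z-enal may isomerise to the E-enal before or during olefination; the resulting (2E,4E)-dienoate would later deliver a (7Z)-diene and the wrong C8 configuration. The fallback never handles a Z-enal; it sets out from ylide 2 and returns at 4. Wittig reaction of 2 with 2,2-dimethoxyacetaldehyde gives methyl (E)-4,4-dimethoxy-2-methylbut-2-enoate F9. Aqueous acid frees the aldehyde, methyl (E)-2-methyl-4-oxobut-2-enoate F10. A salt-free Wittig reaction with propylidenetriphenylphosphorane (from the propylphosphonium bromide and NaN(SiMe3)2, THF, −78 °C) then builds the 4,5-bond Z under kinetic control of the non-stabilised ylide and gives 4.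

**Further compounds**

F1 | step 19 | (1E,5R,6S)-1-iodo-2,5-dimethyl-5,6,7-tris(triethylsilyloxy)hept-1-ene | I/C=C(\C)CC[C@@](C)(O[Si](CC)(CC)CC)[C@@H](O[Si](CC)(CC)CC)CO[Si](CC)(CC)CC
F2 | step 19 | 2-(trimethylsilyl)ethyl (2S,3E,5E)-2-[(4E,8R,9S)-3-hydroxy-5,8-dimethyl-8,9,10-tris(triethylsilyloxy)dec-4-en-1-yl]-2-methylhepta-3,5-dienoate (C1 carbinol epimers) | C/C=C/C=C/[C@@](C)(C(=O)OCC[Si](C)(C)C)CCC(O)/C=C(\C)CC[C@@](C)(O[Si](CC)(CC)CC)[C@@H](O[Si](CC)(CC)CC)CO[Si](CC)(CC)CC
F3 | step 19 | 2-(trimethylsilyl)ethyl (2S,3E,5E)-2-[(4E,8R,9S)-5,8-dimethyl-3-oxo-8,9,10-tris(triethylsilyloxy)dec-4-en-1-yl]-2-methylhepta-3,5-dienoate | C/C=C/C=C/[C@@](C)(C(=O)OCC[Si](C)(C)C)CCC(=O)/C=C(\C)CC[C@@](C)(O[Si](CC)(CC)CC)[C@@H](O[Si](CC)(CC)CC)CO[Si](CC)(CC)CC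
F4 | step 19 | cis-fused decalone: C1 ketone, C10–H cis to C5–H, C6=C7, otherwise as 31 | CC[Si](CC)(CC)OC[C@H](O[Si](CC)(CC)CC)[C@](C)(O[Si](CC)(CC)CC)CC[C@]1(C)[C@H]2C(=O)CC[C@](C)(C(=O)OCC[Si](C)(C)C)[C@H]2C=C[C@H]1C
F5 | step 19 | C1 enol triflate of F4 (C1=C10, trifluoromethanesulfonyloxy on C1) | CC[Si](CC)(CC)OC[C@H](O[Si](CC)(CC)CC)[C@](C)(O[Si](CC)(CC)CC)CC[C@]1(C)C2=C(OS(=O)(=O)C(F)(F)F)CC[C@](C)(C(=O)OCC[Si](C)(C)C)[C@H]2C=C[C@H]1C
F6 | step 4 | racemic (3E,5E)-2-methyl-2-(prop-2-en-1-yl)hepta-3,5-dienoic acid | C/C=C/C=C/C(C)(C(=O)O)CC=C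
F7 | step 4 | racemic (3E,5E)-2-methyl-2-(prop-2-en-1-yl)hepta-3,5-dienoyl chloride | C/C=C/C=C/C(C)(C(=O)Cl)CC=C
F8 | step 4 | (R)-4-isopropyl-3-[(2R,3E,5E)-2-methyl-2-(prop-2-en-1-yl)hepta-3,5-dienoyl]-1,3-oxazolidin-2-one | C/C=C/C=C/[C@](C)(C(=O)N1[C@H](C(C)C)COC1=O)CC=C
F9 | step 1 | methyl (E)-4,4-dimethoxy-2-methylbut-2-enoate | COC(OC)/C=C(\C)C(=O)OC
F10 | step 1 | methyl (E)-2-methyl-4-oxobut-2-enoate | O=C/C=C(\C)C(=O)OC
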